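## Structural features

The target is a tetrahydrofuran (O1, C2–C5). Ring A (3,4-dimethoxyphenyl) sits on C2, a hydroxymethyl arm (C9) on C3, and an aroyl group on C4 whose ketone carbon C7' is bonded to ring B (3,4,5-trimethoxyphenyl); C5 is a bare CH2. The three stereocentres are contiguous, C2 (S), C3 (S) and C4 (R), with ring A and C9 cis and C9 and the aroyl group trans. C4 lies α to the ketone and can be equilibrated, which helps because the 3,4-trans arrangement avoids an all-cis ring; C3 cannot be corrected once it is set. The fragile points are the β-alkoxy ketone (O1–C5–C4–C7', open to retro-oxa-Michael ring opening), the benzylic C2–O1 bond on an electron-rich arene (acid-labile, and with it the C2 configuration), and the γ-hydroxy ketone, which closes to a hemiketal whenever C9 and the aroyl group are cis. The real difficulty is the contra-thermodynamic 2,3-cis relationship together with the absolute configuration at C2, from which the other centres must be derived. The key step uses two facts: C5 is an unsubstituted carbon β to the C4 carbonyl carbon, so O1–C5 can come from conjugate addition to a methylenemalonate, and C3–C9 can be read as a former alkyne, so C3–C4 can come from a carbocyclisation. This leaves C3 as an exocyclic methylene next to C2, and C4 with two esters, one to become the ketone by way of a lactone and one to leave as CO2.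

## Logic of the disconnections

17 to 15. The C4–H bond is traced back to a C4–CO2Me bond. The cut is placed there because C4 is α to the ketone and settles trans to C9 by equilibration, so its configuration does not have to be built. The gain is a quaternary, malonate-type C4. The forward step must remove the ester under near-neutral conditions that spare the β-alkoxy ketone and the C2–O1 bond, and must end with C4 equilibrated.

15 to 11 and 13 (made from 12). The C7'–ring B bond is cut and the freed C9 hydroxyl is tied back to C7' as a lactone, because a γ-hydroxy aryl ketone is the adduct of an aryl anion and a γ-lactone. Ring B leaves as 13, and the cis ring fusion of 11 decides which of the two C4 carbonyl groups becomes the ketone. The forward step must stop at single addition and must choose the lactone over the remaining methyl ester.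

11 to 8. The lactone C–O bond, the C9–O bond and the C3–H bond are cut, which leads to an exocyclic C3=C9 alkene. This removes the C3 and C4 stereocentres together (the two esters of 8 are identical) and leaves C2 as the only stereocentre. The forward hydroboration must take the alkene face anti to ring A so that C9 ends cis to it.

8 to 4 and 6 (key disconnection). O1–C5 and C3–C4 are cut, which opens the ring and removes two skeletal bonds. What remains is a propargylic alcohol with one stereocentre and a three-carbon acceptor. The forward step needs the alkoxide addition and ring closure to outrun oligomerisation of 6, closure in the 5-exo-dig sense, and no migration of the new alkene toward C2.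

4 to 3, then 1 and 2. The stereocentre of 4 is traced to racemic 3, and the bond between C2 and the alkyne is cut. Resolution is chosen over asymmetric reduction of the corresponding aryl ethynyl ketone, because in that ketone two π-substituents flank the carbonyl and the terminal ynone is a Michael acceptor. The forward resolution must be stopped just past half conversion; half of 3 is lost, which is tolerable two steps from cheap materials.

6 to 5. The C=CH2 bond is cut to a malonate and a one-carbon aldehyde. The forward condensation must deliver the monomer freshly distilled, since it polymerises with nucleophiles.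

## Other disconnections considered

Alternative 1: The cut is the C3–C4 bond, made by a 1,2-shift, so the tetrahydrofuran is traced to a six-membered ring O1–C2–C3–C7'–C4–C5, the α-diazo ketone A1. In the forward direction, photolysis of A1 expels N2, C3 migrates from C7' to C4 with retention (Wolff rearrangement), and the ketene at C7' is trapped as the all-cis N-methoxy-N-methylamide A2. Aryl addition, C4 epimerisation and desilylation would follow.
- In its favour: the pyranone behind A1 could come from a catalytic enantioselective hetero-Diels–Alder reaction of 1, setting C2 and C3 together without discarding half of the material. On this point it is better than the resolution in the chosen plan. The amide of A2 also accepts exactly one aryl nucleophile with no competing ester, which is better than step 6 of the chosen plan.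
- Against it here: in the pyranone, C3 is α to the ketone and must stay cis to ring A, the less stable arrangement, through alkene reduction and regioselective diazo transfer at C4. The carbene can also undergo a 1,2-hydride shift from C5. A silyl group must be put on and removed, and photolysis limits scale.
- Comparison: both plans end with the same C4 equilibration. The ring contraction is stereospecific at C3, whereas the chosen plan depends on the facial selectivity of a hydroboration; that is a point for the alternative, but the chosen plan never carries an epimerisable C3. The alternative would need roughly nine to ten steps against seven.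

Alternative 2: The cuts are O1–C5, C4–C7' and C7'–ring B in one operation, leading to the α-hydroxyallene A3, the boronic acid A4 and carbon monoxide A5. In the forward direction, with PdCl2(MeCN)2, the C2 hydroxyl of A3 adds to the terminal allene carbon; the C4 vinylpalladium inserts A5 and is arylated by A4 to give the 2,5-dihydrofuran A6.
- In its favour: three bonds, ring B and the ketone at the right oxidation level arrive in one step, with no organolithium and no decarboxylation. In convergence it is better than the chosen plan.
- Against it here: A6 has a tetrasubstituted C3=C4 alkene, so C3 and C4 both remain to be set, by syn hydrogenation anti to ring A and then C4 epimerisation. C2 in A6 is benzylic, allylic and α to oxygen, so hydrogenolysis, double-bond migration and aromatisation to a furan threaten the one centre that carries the chirality. The palladium step can also couple without inserting A5, or carbopalladate the allene. A3 itself needs an enantioselective, regiocontrolled allenylation of 1.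
- Comparison: the chosen plan sets C3 on a 1,1-disubstituted alkene, which is easier than reducing a tetrasubstituted enone. Both key steps begin with O–C5 bond formation by the C2 oxygen and follow with C–C bond formation at C4, so the logic is alike. At about six to seven steps the alternative is the equal of the chosen plan in length.

Alternative 3: The cuts are O1–C2 and C4–C5, leading to the lactone-fused donor–acceptor cyclopropane A7 and formaldehyde A8. In the forward direction, Sn(OTf)2 activates A7, the oxygen of A8 opens C2 with inversion, and the C4 enolate closes on the carbon of A8. The product is the cis-fused lactone ester A9, which is the same compound as 11 of the chosen route.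
- In its favour: inversion at C2 turns the exo-aryl cyclopropane, the isomer expected from intramolecular cyclopropanation of an (E)-cinnamyl diazomalonate, into the 2,3-cis tetrahydrofuran. The C2/C3 relationship is then fixed by a stereospecific mechanism and not by facial selectivity, which is better than the chosen plan on this point. The endgame from A9 is identical to steps 6 and 7, so there the two plans are equal.
- Against it here: ring A is a very strong donor, so the Lewis acid can open A7 reversibly to a benzylic zwitterion and erode its diastereomeric purity before A8 is captured. A8 must be delivered as the monomer and is a weaker, oligomerising partner than the aryl aldehydes on which this cycloaddition type rests. Enantioselective intramolecular cyclopropanation of diazomalonates is usually less secure than a lipase resolution, and a lactone/ester pair chelates tin less well than a 1,1-diester.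
- Comparison: about eight steps against seven. The chosen plan reaches the same lactone from a resolved alcohol whose configuration is not at risk in the ring-forming step.

Key step: step 4

Remarks on the chemistry:
- The stereocentre of 4 is set by lipase resolution of 3 and not by transfer hydrogenation of the ynone; the reason is in step 2.
- The benzylic carbon keeps one spatial arrangement throughout. Its descriptor is S in 4, 7 and 9–17 but R in 8, only because the CIP ranking of ring A against the neighbouring ring carbon changes.
- Compound 15 is drawn as the open hydroxy ketone. It is assumed to equilibrate with its ring tautomer (the neutral form of 14), and either form enters step 7.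

## Route

Step 1
Reactants: 1 3,4-dimethoxybenzaldehyde (veratraldehyde); 2 ethynylmagnesium bromide
Product: 3 rac-1-(3,4-dimethoxyphenyl)prop-2-yn-1-ol
Conditions: 2 (0.5 M in THF, 1.2 equiv), THF, 0 °C to rt; sat. aq NH4Cl
Reagents that add atoms: none
Why: Grignard 1,2-addition of an alkynyl nucleophile to a non-enolisable aromatic aldehyde; the racemate is wanted because the stereocentre is set by resolution in step 2.

Step 2
Reactants: 3 rac-1-(3,4-dimethoxyphenyl)prop-2-yn-1-ol
Product: 4 (1S)-1-(3,4-dimethoxyphenyl)prop-2-yn-1-ol
Conditions: immobilised Candida antarctica lipase B, vinyl acetate (3 equiv), MTBE, 30 °C, stopped just past half conversion (chiral HPLC); chromatography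
Reagents that add atoms: none
Why: Enzymatic kinetic resolution by lipase-catalysed transesterification with an irreversible acyl donor: with ring A as the large and ethynyl as the medium substituent the lipase should acylate the (R)-alcohol, so the alcohol left behind is (S) and should be enantiomerically pure once conversion passes one half. This replaces transfer hydrogenation of the aryl ethynyl ketone with RuCl(p-cymene)(TsDPEN), where two π-substituents compete for the catalyst and the terminal ynone is a Michael acceptor toward the alcohol solvent.

Step 3
Reactants: 5 dimethyl malonate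
Product: 6 dimethyl 2-methylidenepropanedioate (dimethyl methylenemalonate)
Conditions: (CH2O)n, Cu(OAc)2·H2O (cat.), KOAc (cat.), AcOH, 100 °C; distillation at reduced pressure; used the same day
Reagents that add atoms: formaldehyde (as paraformaldehyde), C=O
Why: Knoevenagel condensation of the malonate with formaldehyde and dehydration, the monomer being freed from its oligomers by distillation; it polymerises with nucleophiles and is therefore not stored.

Step 4
Reactants: 4 (1S)-1-(3,4-dimethoxyphenyl)prop-2-yn-1-ol; 6 dimethyl 2-methylidenepropanedioate
Product: 8 dimethyl (5R)-5-(3,4-dimethoxyphenyl)-4-methylideneoxolane-3,3-dicarboxylate, via oxa-Michael adduct 7 (not isolated)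
Conditions: t-BuOK (10 mol%), CuI (5 mol%), THF, argon, rt; 6 (1.3 equiv) in THF added over 2 h; AcOH quench
Reagents that add atoms: none
Why: Catalytic t-BuOK turns 4 into its alkoxide, which adds to the unsubstituted β-carbon of 6 (oxa-Michael addition, O1–C5) and gives the malonate anion of 7. CuI converts the terminal alkyne into a copper acetylide, and the malonate carbon adds across the activated triple bond at its internal carbon (C3–C4), a Conia-ene-type carbocupration. The ring closes in the 5-exo-dig mode: the internal alkyne carbon is reached through a five-membered transition state, whereas 6-endo-dig attack would have to occur at the copper-bearing terminal carbon. The vinylcopper is protonated by a further molecule of 4, which releases 8 with its exocyclic methylene and regenerates the alkoxide, so base and copper both turn over. The closest known reaction type is the base and copper iodide promoted addition–carbocyclisation of propargylic alcohols with alkylidene malonates to 3-methylenetetrahydrofurans. No stereocentre is formed; C2 is carried over from 4 untouched. Ring closure must outrun anionic oligomerisation of 6, which slow addition of 6 to the alkoxide and excess alcohol should secure. The exocyclic alkene must stay out of conjugation with ring A, which the weak catalytic base (a malonate and a secondary alkoxide) at room temperature should secure.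

Step 5
Reactants: 8 dimethyl (5R)-5-(3,4-dimethoxyphenyl)-4-methylideneoxolane-3,3-dicarboxylate
Product: 11 methyl (3aS,6S,6aS)-6-(3,4-dimethoxyphenyl)-3-oxotetrahydro-1H,3H-furo[3,4-c]furan-3a(4H)-carboxylate, via B-alkyl-9-BBN adduct 9 (not isolated), via hydroxy diester 10 (not isolated)
Conditions: 9-BBN (0.5 M in THF, 1.5 equiv), 0 to 40 °C; NaBO3·4H2O, H2O, rt; PPTS (cat.), PhMe, 50 °C
Reagents that add atoms: sodium perborate (NaBO3·4H2O), [Na+].[Na+].O[B-]1(O)OO[B-](O)(O)OO1 (9-BBN, B1C2CCCC1CCC2, leaves atoms only in 9)
Why: Hydroboration–oxidation followed by lactonisation: 9-BBN puts boron on the terminal carbon C9 and delivers hydrogen to C3 from the face anti to ring A on the neighbouring C2, so C9 should end cis to ring A (C3 S). The new alcohol closes on the ester that is cis to it (the two esters at C4 are identical), which gives the cis-fused γ-lactone and thereby fixes C4.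

Step 6
Reactants: 11 methyl (3aS,6S,6aS)-6-(3,4-dimethoxyphenyl)-3-oxotetrahydro-1H,3H-furo[3,4-c]furan-3a(4H)-carboxylate; 12 5-bromo-1,2,3-trimethoxybenzene
Product: 15 methyl (3R,4S,5S)-5-(3,4-dimethoxyphenyl)-4-(hydroxymethyl)-3-(3,4,5-trimethoxybenzoyl)oxolane-3-carboxylate, via 3,4,5-trimethoxyphenyllithium 13 (not isolated), via lithium hemiketal 14 (not isolated)
Conditions: 12 (1.2 equiv), n-BuLi (1.15 equiv), THF, −78 °C; then 11, −78 °C; sat. aq NH4Cl at −78 °C
Reagents that add atoms: none
Why: Bromine–lithium exchange followed by addition of the aryllithium to the lactone carbonyl (nucleophilic acyl addition): the γ-lactone is the more electrophilic of the two carbonyl groups, and its adduct 14 is a cyclic lithium hemiketal that does not collapse at −78 °C, which should stop the reaction at single addition. Compound 11 has no acidic α-hydrogen, so enolisation cannot compete.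

Step 7
Reactants: 15 methyl (3R,4S,5S)-5-(3,4-dimethoxyphenyl)-4-(hydroxymethyl)-3-(3,4,5-trimethoxybenzoyl)oxolane-3-carboxylate
Product: 17 [(3R,4S,5S)-5-(3,4-dimethoxyphenyl)-4-(hydroxymethyl)oxolan-3-yl](3,4,5-trimethoxyphenyl)methanone (the target), via keto acid 16 (not isolated)
Conditions: LiCl (3 equiv), H2O (2 equiv), DMSO, 140 °C
Reagents that add atoms: none
Why: Krapcho demethoxycarbonylation: chloride demethylates the ester by SN2 attack, the β-keto carboxylate 16 loses CO2, and the enol is protonated. C4 is α to the ketone and should equilibrate to the aroyl group trans to the C3 hydroxymethyl arm (C4 R), the all-cis ring being the strained alternative.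

## Compound list

1 | 3,4-dimethoxybenzaldehyde (veratraldehyde) | COc1ccc(C=O)cc1OC | starting material
2 | ethynylmagnesium bromide | C#C[Mg]Br | starting material
3 | rac-1-(3,4-dimethoxyphenyl)prop-2-yn-1-ol | COc1ccc(C(C#C)O)cc1OC | intermediate
4 | (1S)-1-(3,4-dimethoxyphenyl)prop-2-yn-1-ol | COc1ccc([C@H](C#C)O)cc1OC | intermediate
5 | dimethyl malonate | COC(=O)CC(=O)OC | starting material
6 | dimethyl 2-methylidenepropanedioate | C=C(C(=O)OC)C(=O)OC | intermediate
7 | dimethyl 2-({[(1S)-1-(3,4-dimethoxyphenyl)prop-2-yn-1-yl]oxy}methyl)propanedioate, formed as its enolate | COc1ccc([C@H](C#C)OCC(C(=O)OC)C(=O)OC)cc1OC | intermediate (not isolated)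
8 | dimethyl (5R)-5-(3,4-dimethoxyphenyl)-4-methylideneoxolane-3,3-dicarboxylate | COc1ccc([C@H]2OCC(C(=O)OC)(C(=O)OC)C2=C)cc1OC | intermediate
9 | dimethyl (4R,5S)-4-[(9-borabicyclo[3.3.1]nonan-9-yl)methyl]-5-(3,4-dimethoxyphenyl)oxolane-3,3-dicarboxylate | COc1ccc([C@H]2OCC(C(=O)OC)(C(=O)OC)[C@H]2CB3C4CCCC3CCC4)cc1OC | intermediate (not isolated)
10 | dimethyl (4S,5S)-5-(3,4-dimethoxyphenyl)-4-(hydroxymethyl)oxolane-3,3-dicarboxylate | COc1ccc([C@H]2OCC(C(=O)OC)(C(=O)OC)[C@H]2CO)cc1OC | intermediate (not isolated)
11 | methyl (3aS,6S,6aS)-6-(3,4-dimethoxyphenyl)-3-oxotetrahydro-1H,3H-furo[3,4-c]furan-3a(4H)-carboxylate (cis-fused lactone, ring A cis to the lactone CH2) | COc1ccc([C@H]2OC[C@@]3(C(=O)OC)C(=O)OC[C@@H]23)cc1OC | intermediate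
12 | 5-bromo-1,2,3-trimethoxybenzene | COc1cc(Br)cc(OC)c1OC | starting material
13 | 3,4,5-trimethoxyphenyllithium | [Li]c1cc(OC)c(OC)c(OC)c1 | intermediate (not isolated)
14 | methyl (3aR,6S,6aS)-6-(3,4-dimethoxyphenyl)-3-hydroxy-3-(3,4,5-trimethoxyphenyl)tetrahydro-1H,3H-furo[3,4-c]furan-3a(4H)-carboxylate, formed as its lithium alkoxide, hemiketal carbon not assigned | COc1ccc([C@H]2OC[C@@]3(C(=O)OC)C(O)(c4cc(OC)c(OC)c(OC)c4)OC[C@@H]23)cc1OC | intermediate (not isolated)
15 | methyl (3R,4S,5S)-5-(3,4-dimethoxyphenyl)-4-(hydroxymethyl)-3-(3,4,5-trimethoxybenzoyl)oxolane-3-carboxylate | COc1ccc([C@H]2OC[C@@](C(=O)OC)(C(=O)c3cc(OC)c(OC)c(OC)c3)[C@H]2CO)cc1OC | intermediate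
16 | (3R,4S,5S)-5-(3,4-dimethoxyphenyl)-4-(hydroxymethyl)-3-(3,4,5-trimethoxybenzoyl)oxolane-3-carboxylic acid, formed as its lithium salt | COc1ccc([C@H]2OC[C@@](C(=O)O)(C(=O)c3cc(OC)c(OC)c(OC)c3)[C@H]2CO)cc1OC | intermediate (not isolated)
17 | [(3R,4S,5S)-5-(3,4-dimethoxyphenyl)-4-(hydroxymethyl)oxolan-3-yl](3,4,5-trimethoxyphenyl)methanone | COc1ccc([C@H]2OC[C@H](C(=O)c3cc(OC)c(OC)c(OC)c3)[C@H]2CO)cc1OC | target

## Step count and least certain steps

Total step count: 7. Longest linear sequence: 6 steps (steps 1, 2, 4, 5, 6, 7, from 1 to 17); step 3 is a one-step side branch.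

Step 4 (key step). The most likely failure is chain growth: the malonate anion of 7 adds to a second molecule of 6 (anionic oligomerisation) before it closes on the alkyne. A second risk is base-induced migration of the exocyclic double bond toward C2. The fallback sets out from 4 and returns to the route at 16 and 17.
- The acceptor 6 is replaced by the sterically protected, isolable di-tert-butyl 2-methylidenepropanedioate F1, made from di-tert-butyl malonate and paraformaldehyde under the conditions of step 3.
- The same t-BuOK/CuI domino with 4 should give di-tert-butyl (5R)-5-(3,4-dimethoxyphenyl)-4-methylideneoxolane-3,3-dicarboxylate F2.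
- Hydroboration–oxidation as in step 5 should give di-tert-butyl (4S,5S)-5-(3,4-dimethoxyphenyl)-4-(hydroxymethyl)oxolane-3,3-dicarboxylate F3.
- Catalytic t-BuOK in THF should close the lactone to tert-butyl (3aR,6S,6aS)-6-(3,4-dimethoxyphenyl)-3-oxotetrahydro-1H,3H-furo[3,4-c]furan-3a(4H)-carboxylate F4.
- Reagent 13 at −78 °C should open only the lactone, since the tert-butyl ester is inert to it, to give tert-butyl (3R,4S,5S)-5-(3,4-dimethoxyphenyl)-4-(hydroxymethyl)-3-(3,4,5-trimethoxybenzoyl)oxolane-3-carboxylate F5.
- TMSOTf/2,6-lutidine (CH2Cl2, 0 °C) and aqueous work-up should cleave the tert-butyl ester to 16, which decarboxylates on gentle warming to 17.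

Step 6. The risk is loss of chemoselectivity: attack of 13 on the methyl ester, or a second addition. If the lithium hemiketal warms, acyl migration by retro-Claisen cleavage of the C4–C7' bond is also possible. The fallback sets out from 11 and returns at 17.
- The ester is removed first by Krapcho demethoxycarbonylation of 11 (LiCl, wet DMSO, 140 °C), giving the cis-fused lactone (3aS,4S,6aS)-4-(3,4-dimethoxyphenyl)tetrahydro-1H,3H-furo[3,4-c]furan-1-one F6, in which only one carbonyl group is left.
- Reagent 13 at −78 °C then gives the all-cis ketone [(3S,4S,5S)-5-(3,4-dimethoxyphenyl)-4-(hydroxymethyl)oxolan-3-yl](3,4,5-trimethoxyphenyl)methanone F7.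
- Base equilibration at C4 (DBU, CH2Cl2, rt) should convert F7 into 17.

Step 7. The risks are incomplete equilibration at C4, because the cis epimer can be held back as a hemiketal with the C9 hydroxyl, and retro-oxa-Michael opening at O1–C5 at high temperature followed by re-closure through the C9 hydroxyl. The fallback sets out from 15 and returns at 17.
- The C9 hydroxyl is silylated (TBSCl, imidazole, DMF) to methyl (3R,4S,5S)-4-({[tert-butyl(dimethyl)silyl]oxy}methyl)-5-(3,4-dimethoxyphenyl)-3-(3,4,5-trimethoxybenzoyl)oxolane-3-carboxylate F8.
- Krapcho demethoxycarbonylation, with C4 now free to equilibrate and no hydroxyl to interfere, gives [(3R,4S,5S)-4-({[tert-butyl(dimethyl)silyl]oxy}methyl)-5-(3,4-dimethoxyphenyl)oxolan-3-yl](3,4,5-trimethoxyphenyl)methanone F9.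
- HF·pyridine in THF at 0 °C removes the silyl group to give 17.

Step 5. The risks are slow hydroboration of the hindered alkene and insufficient facial discrimination. The C3 epimer would lactonise just as readily, since both faces of C4 carry an ester, and could not be corrected later. The fallback sets out from 8 and returns at 10, which lactonises to 11 as in step 5.
- Epoxidation (m-CPBA, NaHCO3, CH2Cl2) gives dimethyl (4R)-4-(3,4-dimethoxyphenyl)-1,5-dioxaspiro[2.4]heptane-7,7-dicarboxylate F10, as a mixture at the spiro carbon.
- Titanocene-mediated reductive epoxide opening (Cp2TiCl2, Mn, 2,4,6-collidine hydrochloride, 1,4-cyclohexadiene, THF) cleaves the C3–O bond homolytically. The planar C3 radical should take a hydrogen atom anti to ring A, and work-up gives 10.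

## Further compounds

F1 | step 4 | di-tert-butyl 2-methylidenepropanedioate | C=C(C(=O)OC(C)(C)C)C(=O)OC(C)(C)C
F2 | step 4 | di-tert-butyl (5R)-5-(3,4-dimethoxyphenyl)-4-methylideneoxolane-3,3-dicarboxylate | COc1ccc([C@H]2OCC(C(=O)OC(C)(C)C)(C(=O)OC(C)(C)C)C2=C)cc1OC
F3 | step 4 | di-tert-butyl (4S,5S)-5-(3,4-dimethoxyphenyl)-4-(hydroxymethyl)oxolane-3,3-dicarboxylate | COc1ccc([C@H]2OCC(C(=O)OC(C)(C)C)(C(=O)OC(C)(C)C)[C@H]2CO)cc1OC
F4 | step 4 | tert-butyl (3aR,6S,6aS)-6-(3,4-dimethoxyphenyl)-3-oxotetrahydro-1H,3H-furo[3,4-c]furan-3a(4H)-carboxylate | COc1ccc([C@H]2OC[C@@]3(C(=O)OC(C)(C)C)C(=O)OC[C@@H]23)cc1OC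
F5 | step 4 | tert-butyl (3R,4S,5S)-5-(3,4-dimethoxyphenyl)-4-(hydroxymethyl)-3-(3,4,5-trimethoxybenzoyl)oxolane-3-carboxylate | COc1ccc([C@H]2OC[C@@](C(=O)OC(C)(C)C)(C(=O)c3cc(OC)c(OC)c(OC)c3)[C@H]2CO)cc1OC
F6 | step 6 | (3aS,4S,6aS)-4-(3,4-dimethoxyphenyl)tetrahydro-1H,3H-furo[3,4-c]furan-1-one | COc1ccc([C@H]2OC[C@H]3C(=O)OC[C@@H]23)cc1OC
F7 | step 6 | [(3S,4S,5S)-5-(3,4-dimethoxyphenyl)-4-(hydroxymethyl)oxolan-3-yl](3,4,5-trimethoxyphenyl)methanone | COc1ccc([C@H]2OC[C@@H](C(=O)c3cc(OC)c(OC)c(OC)c3)[C@H]2CO)cc1OC
F8 | step 7 | methyl (3R,4S,5S)-4-({[tert-butyl(dimethyl)silyl]oxy}methyl)-5-(3,4-dimethoxyphenyl)-3-(3,4,5-trimethoxybenzoyl)oxolane-3-carboxylate | COc1ccc([C@H]2OC[C@@](C(=O)OC)(C(=O)c3cc(OC)c(OC)c(OC)c3)[C@H]2CO[Si](C)(C)C(C)(C)C)cc1OC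
F9 | step 7 | [(3R,4S,5S)-4-({[tert-butyl(dimethyl)silyl]oxy}methyl)-5-(3,4-dimethoxyphenyl)oxolan-3-yl](3,4,5-trimethoxyphenyl)methanone | COc1ccc([C@H]2OC[C@H](C(=O)c3cc(OC)c(OC)c(OC)c3)[C@H]2CO[Si](C)(C)C(C)(C)C)cc1OC
F10 | step 5 | dimethyl (4R)-4-(3,4-dimethoxyphenyl)-1,5-dioxaspiro[2.4]heptane-7,7-dicarboxylate | COc1ccc([C@H]2OCC(C(=O)OC)(C(=O)OC)C23CO3)cc1OC
A1 | alternative 1 | (2S,3S)-3-({[tert-butyl(dimethyl)silyl]oxy}methyl)-5-diazo-2-(3,4-dimethoxyphenyl)oxan-4-one | COc1ccc([C@H]2OCC(=[N+]=[N-])C(=O)[C@H]2CO[Si](C)(C)C(C)(C)C)cc1OC
A2 | alternative 1 | (3S,4S,5S)-4-({[tert-butyl(dimethyl)silyl]oxy}methyl)-5-(3,4-dimethoxyphenyl)-N-methoxy-N-methyloxolane-3-carboxamide | COc1ccc([C@H]2OC[C@@H](C(=O)N(C)OC)[C@H]2CO[Si](C)(C)C(C)(C)C)cc1OC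
A3 | alternative 2 | (1R)-2-({[tert-butyl(dimethyl)silyl]oxy}methyl)-1-(3,4-dimethoxyphenyl)buta-2,3-dien-1-ol | COc1ccc([C@@H](O)C(CO[Si](C)(C)C(C)(C)C)=C=C)cc1OC
A4 | alternative 2 | (3,4,5-trimethoxyphenyl)boronic acid | COc1cc(B(O)O)cc(OC)c1OC
A5 | alternative 2 | carbon monoxide | [C-]#[O+]
A6 | alternative 2 | [(5R)-4-({[tert-butyl(dimethyl)silyl]oxy}methyl)-5-(3,4-dimethoxyphenyl)-2,5-dihydrofuran-3-yl](3,4,5-trimethoxyphenyl)methanone | COc1ccc([C@H]2OCC(C(=O)c3cc(OC)c(OC)c(OC)c3)=C2CO[Si](C)(C)C(C)(C)C)cc1OC
A7 | alternative 3 | methyl (1R,5S,6R)-6-(3,4-dimethoxyphenyl)-2-oxo-3-oxabicyclo[3.1.0]hexane-1-carboxylate | COc1ccc([C@H]2[C@@H]3COC(=O)[C@]23C(=O)OC)cc1OC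
A8 | alternative 3 | formaldehyde | C=O
A9 | alternative 3 | methyl (3aS,6S,6aS)-6-(3,4-dimethoxyphenyl)-3-oxotetrahydro-1H,3H-furo[3,4-c]furan-3a(4H)-carboxylate | COc1ccc([C@H]2OC[C@@]3(C(=O)OC)C(=O)OC[C@@H]23)cc1OC
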